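**Retrosynthetic overview**
1. The target is the 2-O-angeloyl, 6-O-(3,4,5-trimethoxybenzoyl) diester of a cis-fused hydroazulene triol; both esters go on late (angelate last), and the C8(Me)=C9 olefin comes from a C9 ketone via an exo-methylene ketone and an enol triflate.
2. Key disconnections are C5–C6 and C1–C10: the 6,9-diketone is the retro-aldol product of a cyclobutanol, so the seven-membered ring (C5, C6, C7, C8, C9, C10, C1) arises from the five-membered ring of cyclopentane-1,3-dione (C6–C10) by insertion of the ring-fusion carbons C5 and C1 of a cyclopentene (de Mayo sequence, five to seven).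
3. Enabling feature: O4 and O6 are 1,3-related across the ring-fusion carbon C5, C6 and C9 are 1,5-related through C5–C1–C10, and both new ring bonds lie on the face of O4; one silicon atom can therefore tie the dione enol oxygen (future O6) to O4 and deliver the enone to that face, which gives the cis fusion and the quaternary C1.
4. Order of ring formation: the five-membered ring C1–C5 comes from enantiopure 4-silyloxycyclopentenone (C2 from the starting material, C4 by 1,4-anti Grignard addition); the cyclobutane is closed photochemically and opened in the same step to the seven-membered ring.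
5. After the key step, C6 is set by hydride delivery from the 4-hydroxyl.

Key step: step 5

Remark: positions are numbered as in the daucane skeleton (C1 angular C–Me, C2 CH–O-angeloyl, C3 CH2, C4 C(OH)(iPr), C5 ring-fusion CH, C6 CH–O-aroyl, C7 CH2, C8 C(Me)=, C9 =CH, C10 CH2), and β is the face of the C1 methyl group; the target is then 1β-Me, 5β-H (cis-fused), 2α-O, 4α-OH, 4β-iPr, 6β-O, i.e. (1S,3S,3aR,4R,8aR) in azulene numbering.

**Step 1**
Reactants: 1 (S)-4-(tert-butyldimethylsilyloxy)cyclopent-2-en-1-one
Product: 2 (3S,4S)-4-(tert-butyldimethylsilyloxy)-3-methyl-1-(trimethylsilyloxy)cyclopent-1-ene (methyl trans to OTBS)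
Conditions: Me2CuLi, Me3SiCl, THF, −78 °C
Reagents that add atoms: lithium dimethylcuprate, [Li+].C[Cu-]C; chlorotrimethylsilane, C[Si](C)(C)Cl
Why: Me3SiCl-accelerated cuprate conjugate addition should deliver the methyl group anti to the silyloxy group and trap the regiodefined enolate as its silyl enol ether, so that no enolate equilibration towards C5 and no loss of silanol can occur (the new methine centre is removed again in step 2).

**Step 2**
Reactants: 2 silyl enol ether
Product: 3 (S)-4-(tert-butyldimethylsilyloxy)-3-methylcyclopent-2-en-1-one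
Conditions: Pd(OAc)2 (1.1 equiv), MeCN, rt
Reagents that add atoms: none
Why: Saegusa–Ito oxidation, in which the palladium enolate can undergo β-hydride elimination only towards the methyl-bearing carbon, should regenerate the enone with the methyl group on the β-carbon and leave the silyloxy stereocentre untouched.

**Step 3**
Reactants: 3 β-methyl enone
Product: 4 (1S,4S)-4-(tert-butyldimethylsilyloxy)-3-methyl-1-(propan-2-yl)cyclopent-2-en-1-ol (OH cis to OTBS)
Conditions: iPrMgCl, LaCl3·2LiCl, THF, −20 °C
Reagents that add atoms: isopropylmagnesium chloride, CC(C)[Mg]Cl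
Why: Lanthanide-promoted 1,2-addition of the Grignard reagent (which suppresses enolisation and β-hydride reduction) should occur on the carbonyl face anti to the bulky silyloxy group, placing the new tertiary hydroxyl cis to OTBS (future 4α-OH, 4β-isopropyl).

**Step 4**
Reactants: 4 tertiary allylic alcohol; 5 cyclopentane-1,3-dione
Product: 7 mixed silaketal 3-{[{[(1S,4S)-4-(tert-butyldimethylsilyloxy)-3-methyl-1-(propan-2-yl)cyclopent-2-en-1-yl]oxy}di(propan-2-yl)silyl]oxy}cyclopent-2-en-1-one, via silyl triflate 6 (not isolated)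
Conditions: iPr2Si(OTf)2, Et3N, CH2Cl2, −78 to 0 °C; then 5, Et3N, 0 °C to rt; salts filtered off, used crude
Reagents that add atoms: di(propan-2-yl)silanediyl bis(trifluoromethanesulfonate), CC(C)[Si](OS(=O)(=O)C(F)(F)F)(OS(=O)(=O)C(F)(F)F)C(C)C
Why: Sequential silyl ether formation with a silyl bis-triflate should work because the hindered tertiary alcohol takes up only one Si–OTf bond and the remaining one silylates the acidic enol oxygen of the dione (vinylogous silyl ester), giving the silicon tether anchored on the future 4α-oxygen.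

**Step 5**
Reactants: 7 mixed silaketal
Product: 10 2α-(tert-butyldimethylsilyloxy)-4α-hydroxy-4β-isopropyl-1β-methyl-5β-H-bicyclo[5.3.0]decane-6,9-dione (cis-fused), via cyclobutane photoadduct 8 (not isolated), via cyclobutanol 9 (not isolated)
Conditions: hν (300 nm, Pyrex), CH2Cl2, 0 °C; then HF·pyridine, pyridine, THF, 0 °C
Reagents that add atoms: none
Why: Proposed new method: a de Mayo reaction ([2+2] enone–alkene photocycloaddition, then retro-aldol) in which a disposable O–Si–O tether through the enol oxygen of the 1,3-dione carries the alkene partner, a combination not known as such, the closest known reaction types being the intramolecular photocycloaddition/retro-aldol ring enlargement of protected 1,3-dione enols onto cyclopentenes and silicon-tethered enone–alkene [2+2] photocycloadditions. The triplet β-silyloxy enone should bond through its β-carbon (C6) to C5 of the alkene (6-exo-trig closure of the 1,3-dioxa-2-silacyclohexane ring, leaving the tertiary C1 radical), and the 1,4-biradical should collapse by C10–C1 bond formation to the cis-fused cyclobutane 8. Buffered HF·pyridine should cleave the cyclic dialkoxysilane faster than the hindered secondary TBS ether, and the freed cyclobutanol 9, a strained β-hydroxy ketone, should open by retro-aldol cleavage of the C6–C10 bond, so that the five-membered dione ring is enlarged by C5 and C1 to the cycloheptane-1,4-dione of 10. The quaternary C1 and C5 are both set by the tether, which is anchored on the 4α-oxygen and forces suprafacial addition to the α face, hence the cis ring fusion with 1β-methyl and 5β-H. The step needs head-to-head regiochemistry, which the four-atom C4–O–Si–O link secures because the enol carbon can reach only C5, and it needs non-basic unmasking so that 5-H does not epimerise and the tertiary aldol C4–C5–C6 does not cleave.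

**Step 6**
Reactants: 10 hydroxy diketone
Product: 11 2α-(tert-butyldimethylsilyloxy)-4α,6β-dihydroxy-9-ketone (cis-fused core as in 10)
Conditions: Me4NBH(OAc)3, MeCN/AcOH, −30 °C
Reagents that add atoms: none
Why: Evans–Saksena hydroxyl-directed reduction, in which the tertiary 4α-hydroxyl exchanges onto boron and delivers hydride internally to the α face of the C6 carbonyl, should give the 6β-alcohol (1,3-anti diol) while the remote C9 ketone is not reduced by the triacetoxyborohydride.

**Step 7**
Reactants: 11 diol ketone; 12 3,4,5-trimethoxybenzoyl chloride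
Product: 13 6β-(3,4,5-trimethoxybenzoyloxy)-2α-(tert-butyldimethylsilyloxy)-4α-hydroxy-9-ketone
Conditions: Et3N, DMAP (cat.), CH2Cl2, 0 °C to rt
Reagents that add atoms: none
Why: DMAP-catalysed acylation should be selective for the only secondary hydroxyl, because the tertiary 4-OH next to the isopropyl group is too hindered to react.

**Step 8**
Reactants: 13 keto ester
Product: 16 8-methylidene-9-ketone (other groups as in 13), via Mannich base 14 (not isolated), via methiodide 15 (not isolated)
Conditions: LiN(iPr)2 (2.2 equiv), THF, −78 °C; CH2=NMe2+ I−, −78 to 0 °C; then MeI, CH2Cl2, rt; then DBU, rt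
Reagents that add atoms: N,N-dimethylmethaniminium iodide, C=[N+](C)C.[I-]; iodomethane, CI (atoms retained only in intermediate 15)
Why: Eschenmoser α-methylenation should work because kinetic deprotonation of the C9 ketone occurs at C8 and not at the neopentyl C10 next to the quaternary C1, after which aminomethylation, quaternisation and E1cB elimination give the exo-methylene ketone.

**Step 9**
Reactants: 16 exo-methylene ketone
Product: 17 C8(Me)=C9 enol triflate (9-trifluoromethanesulfonyloxy-8-methyl-8-ene; other groups as in 13)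
Conditions: LiBH(sec-Bu)3, THF, −78 °C; then N-(5-chloropyridin-2-yl)triflimide, −78 to 0 °C
Reagents that add atoms: N-(5-chloropyridin-2-yl)-1,1,1-trifluoro-N-(trifluoromethylsulfonyl)methanesulfonamide, FC(F)(F)S(=O)(=O)N(c1ccc(Cl)cn1)S(=O)(=O)C(F)(F)F
Why: Conjugate reduction of the β-unsubstituted enone by the hindered borohydride should give regiospecifically the C8=C9 enolate, and O-triflation of this enolate fixes the double bond between C8 (now carrying the methyl group) and C9.

**Step 10**
Reactants: 17 enol triflate
Product: 18 2α-(tert-butyldimethylsilyloxy)-4α-hydroxy-6β-(3,4,5-trimethoxybenzoyloxy)-8-ene (C8-methyl, C9-H)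
Conditions: Pd(OAc)2 (cat.), PPh3, HCO2H, Bu3N, DMF, 60 °C
Reagents that add atoms: none
Why: Palladium-catalysed formate reduction of the enol triflate (oxidative addition, formate-to-hydride exchange with loss of CO2, reductive elimination) should replace OTf by H without moving the double bond.

**Step 11**
Reactants: 18 silyl ether
Product: 19 2α,4α-dihydroxy-6β-(3,4,5-trimethoxybenzoyloxy)-8-ene
Conditions: HF·pyridine, THF, 0 °C to rt
Reagents that add atoms: none
Why: Fluoride-mediated cleavage of the secondary TBS ether under non-basic conditions should free the 2-OH without migration of the C6 aroyl group.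

**Step 12**
Reactants: 19 diol ester; 20 angelic acid
Product: 22 target CNP0112256.1, via mixed anhydride 21 (not isolated)
Conditions: 20, 2,4,6-Cl3C6H2COCl, Et3N, toluene, rt; then 19, toluene, 80 °C
Reagents that add atoms: 2,4,6-trichlorobenzoyl chloride, O=C(Cl)c1c(Cl)cc(Cl)cc1Cl (atoms retained only in intermediate 21)
Why: Yamaguchi esterification through the mixed anhydride without nucleophilic catalyst is the established way to acylate with angelic acid without Z-to-E isomerisation to the tiglate, and only the secondary 2-OH should react.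

**Compound list**
1 | (S)-4-(tert-butyldimethylsilyloxy)cyclopent-2-en-1-one | CC(C)(C)[Si](C)(C)O[C@H]1CC(=O)C=C1 | starting material
2 | (3S,4S)-4-(tert-butyldimethylsilyloxy)-3-methyl-1-(trimethylsilyloxy)cyclopent-1-ene | CC(C)(C)[Si](C)(C)O[C@H]1CC(O[Si](C)(C)C)=C[C@@H]1C | intermediate
3 | (S)-4-(tert-butyldimethylsilyloxy)-3-methylcyclopent-2-en-1-one | CC(C)(C)[Si](C)(C)O[C@H]1CC(=O)C=C1C | intermediate
4 | (1S,4S)-4-(tert-butyldimethylsilyloxy)-3-methyl-1-(propan-2-yl)cyclopent-2-en-1-ol | CC(C)(C)[Si](C)(C)O[C@H]1C[C@](O)(C(C)C)C=C1C | intermediate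
5 | cyclopentane-1,3-dione | O=C1CCC(=O)C1 | starting material
6 | {[(1S,4S)-4-(tert-butyldimethylsilyloxy)-3-methyl-1-(propan-2-yl)cyclopent-2-en-1-yl]oxy}di(propan-2-yl)silyl trifluoromethanesulfonate | CC(C)(C)[Si](C)(C)O[C@H]1C[C@](O[Si](C(C)C)(C(C)C)OS(=O)(=O)C(F)(F)F)(C(C)C)C=C1C | intermediate
7 | mixed diisopropylsilaketal of 4 and the enol of 5 | CC(C)(C)[Si](C)(C)O[C@H]1C[C@](O[Si](C(C)C)(C(C)C)OC2=CC(=O)CC2)(C(C)C)C=C1C | intermediate
8 | cyclobutane photoadduct (new bonds C5–C6 and C1–C10 on the α face, O4–Si–O6 bridge, cyclopentanone ring anti to the C1–C5 ring) | CC(C)(C)[Si](C)(C)O[C@H]1C[C@@]2(C(C)C)O[Si](C(C)C)(C(C)C)O[C@@]34CCC(=O)[C@@H]3[C@]1(C)[C@@H]24 | intermediate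
9 | desilylated cyclobutanol (4α-OH, C6-OH, C9 ketone) | CC(C)(C)[Si](C)(C)O[C@H]1C[C@](O)(C(C)C)[C@H]2[C@]3(O)CCC(=O)[C@@H]3[C@@]12C | intermediate
10 | 2α-(tert-butyldimethylsilyloxy)-4α-hydroxy-4β-isopropyl-1β-methyl-5β-H-bicyclo[5.3.0]decane-6,9-dione | CC(C)(C)[Si](C)(C)O[C@H]1C[C@](O)(C(C)C)[C@H]2C(=O)CCC(=O)C[C@@]12C | intermediate
11 | 4α,6β-diol 9-ketone | CC(C)(C)[Si](C)(C)O[C@H]1C[C@](O)(C(C)C)[C@H]2[C@H](O)CCC(=O)C[C@@]12C | intermediate
12 | 3,4,5-trimethoxybenzoyl chloride | COc1cc(cc(OC)c1OC)C(=O)Cl | starting material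
13 | 6β-(3,4,5-trimethoxybenzoate) 9-ketone | CC(C)(C)[Si](C)(C)O[C@H]1C[C@](O)(C(C)C)[C@H]2[C@H](OC(=O)c3cc(OC)c(OC)c(OC)c3)CCC(=O)C[C@@]12C | intermediate
14 | 8-(dimethylaminomethyl) 9-ketone (C8 epimers) | CC(C)(C)[Si](C)(C)O[C@H]1C[C@](O)(C(C)C)[C@H]2[C@H](OC(=O)c3cc(OC)c(OC)c(OC)c3)CC(CN(C)C)C(=O)C[C@@]12C | intermediate
15 | 8-(trimethylammoniomethyl) 9-ketone iodide | CC(C)(C)[Si](C)(C)O[C@H]1C[C@](O)(C(C)C)[C@H]2[C@H](OC(=O)c3cc(OC)c(OC)c(OC)c3)CC(C[N+](C)(C)C)C(=O)C[C@@]12C.[I-] | intermediate
16 | 8-methylidene 9-ketone | CC(C)(C)[Si](C)(C)O[C@H]1C[C@](O)(C(C)C)[C@H]2[C@H](OC(=O)c3cc(OC)c(OC)c(OC)c3)CC(=C)C(=O)C[C@@]12C | intermediate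
17 | C8(Me)=C9 enol triflate | CC(C)(C)[Si](C)(C)O[C@H]1C[C@](O)(C(C)C)[C@H]2[C@H](OC(=O)c3cc(OC)c(OC)c(OC)c3)CC(C)=C(OS(=O)(=O)C(F)(F)F)C[C@@]12C | intermediate
18 | 2-O-TBS ether of the 6-O-aroyl 8-ene | CC(C)(C)[Si](C)(C)O[C@H]1C[C@](O)(C(C)C)[C@H]2[C@H](OC(=O)c3cc(OC)c(OC)c(OC)c3)CC(C)=CC[C@@]12C | intermediate
19 | 2α,4α-diol 6β-(3,4,5-trimethoxybenzoate) | O[C@H]1C[C@](O)(C(C)C)[C@H]2[C@H](OC(=O)c3cc(OC)c(OC)c(OC)c3)CC(C)=CC[C@@]12C | intermediate
20 | angelic acid, (2Z)-2-methylbut-2-enoic acid | C/C=C(/C)C(=O)O | starting material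
21 | angelic 2,4,6-trichlorobenzoic anhydride | C/C=C(/C)C(=O)OC(=O)c1c(Cl)cc(Cl)cc1Cl | intermediate
22 | (1S,3S,3aR,4R,8aR)-3-hydroxy-6,8a-dimethyl-1-{[(2Z)-2-methylbut-2-enoyl]oxy}-3-(propan-2-yl)-1,2,3,3a,4,5,8,8a-octahydroazulen-4-yl 3,4,5-trimethoxybenzoate | C/C=C(/C)C(=O)O[C@H]1C[C@](O)(C(C)C)[C@H]2[C@H](OC(=O)c3cc(OC)c(OC)c(OC)c3)CC(C)=CC[C@@]12C | target

Total step count: 12. Longest linear sequence: 12 steps (from 1).

**Steps most likely to fail**

Step 5 (Proposed new method). The 1,4-biradical may revert or close in the crossed sense next to the bulky 2-silyloxy group, the vinylogous silyl ester may hydrolyse before irradiation, and the unmasking may also remove the TBS group or epimerise C5. The fallback uses only known chemistry, sets out from 4 and 5 and returns at 10. The TBS ether of 4 is removed (Bu4NF, THF) to give the cis-diol F1, whose β face is shielded by the isopropyl group while the α face carries only two hydroxyls. 5 is O-acetylated (AcCl, pyridine) to the enol acetate F2. Classical intermolecular de Mayo irradiation of F2 with F1 (Pyrex, MeCN) should give, after separation from regio- and facial isomers, the head-to-head α-face photoadduct F3. K2CO3 in MeOH at 0 °C should remove the acetate and trigger the same retro-aldol ring enlargement to the dihydroxy dione F4, and silylation of its only secondary hydroxyl (TBSOTf, 2,6-lutidine, −78 °C) returns 10.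

Step 8. Enolisation may occur on the C10 side, or the aroyl group may be transferred to the neighbouring alkoxide in the dianion. The fallback sets out from 13 and returns at 14. 13 is condensed with pyrrolidine (TsOH cat., benzene, reflux with removal of water) to the less hindered enamine F5 (double bond C8=C9, away from the neopentyl C10). This Stork enamine is aminomethylated with CH2=NMe2+ I− under neutral conditions and hydrolysed to the Mannich base 14, from which the route continues.

Step 12. Acylation of the neopentyl 2-OH may be sluggish, and the acyl donor may isomerise from Z to E on prolonged heating. The fallback sets out from 19 and returns at 22. 19 is acylated (DCC, DMAP, CH2Cl2) with 2-[bis(2,2,2-trifluoroethoxy)phosphoryl]propanoic acid to the phosphonate ester F6. A Still–Gennari olefination with acetaldehyde (KN(SiMe3)2, 18-crown-6, THF, −78 °C) then builds the Z-trisubstituted double bond on the ester in place and gives 22.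

**Further compounds**
F1 | step 5 | (1S,4S)-3-methyl-1-(propan-2-yl)cyclopent-2-ene-1,4-diol | O[C@H]1C[C@](O)(C(C)C)C=C1C
F2 | step 5 | 3-oxocyclopent-1-en-1-yl acetate | CC(=O)OC1=CC(=O)CC1
F3 | step 5 | intermolecular head-to-head α-face photoadduct (C6 acetate, 2α,4α-diol, C9 ketone) | O[C@H]1C[C@](O)(C(C)C)[C@H]2[C@]3(OC(C)=O)CCC(=O)[C@@H]3[C@@]12C
F4 | step 5 | 2α,4α-dihydroxy-4β-isopropyl-1β-methyl-5β-H-bicyclo[5.3.0]decane-6,9-dione | O[C@H]1C[C@](O)(C(C)C)[C@H]2C(=O)CCC(=O)C[C@@]12C
F5 | step 8 | 9-(pyrrolidin-1-yl) C8=C9 enamine of 13 | CC(C)(C)[Si](C)(C)O[C@H]1C[C@](O)(C(C)C)[C@H]2[C@H](OC(=O)c3cc(OC)c(OC)c(OC)c3)CC=C(N4CCCC4)C[C@@]12C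
F6 | step 12 | 2-O-{2-[bis(2,2,2-trifluoroethoxy)phosphoryl]propanoyl} ester of 19 | CC(C(=O)O[C@H]1C[C@](O)(C(C)C)[C@H]2[C@H](OC(=O)c3cc(OC)c(OC)c(OC)c3)CC(C)=CC[C@@]12C)P(=O)(OCC(F)(F)F)OCC(F)(F)F
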